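**Strategy**

The upper epicatechin unit is built, not bought: its pyran ring (ring C: O1, C2, C3, C4, C4a, C8a) is closed by a [3+3] annulation of a 3,5-dioxygenated phenol (ring A, supplying O1, C8a, C4a) with a cis-epoxy aldehyde (C4, C3, C2 carrying ring B). One operation joins the aldehyde carbon to the ortho carbon (C4a–C4) and lets the phenol oxygen open the epoxide at its benzylic carbon (O1–C2). It exploits the equivalence of the two ortho carbons of the phloroglucinol-type ring A and the benzylic activation of C2. The resulting flavan-3,4-diol is the C4 electrophile for a benzylated epicatechin gallate dimer; hydrogenolysis ends the route.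

Key step: step 8

Remark: the target is read as epicatechin-(4β→8)-epicatechin 3-O-gallate-(4β→8)-epicatechin 3-O-gallate, all units 2R,3R, with the upper 3-OH free. Diol 15 is drawn as its 4R epimer, but its C4 configuration is of no consequence because C4 is ionised in step 9.

**Route**

Step 1
Reactants: 1 (−)-epicatechin
Product: 2 5,7,3',4'-tetra-O-benzyl-(−)-epicatechin, i.e. (2R,3R)-5,7-bis(benzyloxy)-2-[3,4-bis(benzyloxy)phenyl]chroman-3-ol
Conditions: BnBr (4.4 equiv), K2CO3, DMF, 0 °C → rt, argon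
Reagents that add atoms: benzyl bromide, BrCc1ccccc1
Why: Williamson etherification with K2CO3 should alkylate only the four phenols and leave the much less acidic secondary 3-OH free, the low temperature limiting C-benzylation and C2 epimerisation so that both stereocentres are kept.

Step 2
Reactants: 2 5,7,3',4'-tetra-O-benzyl-(−)-epicatechin; 3 3,4,5-tris(benzyloxy)benzoic acid
Product: 4 hepta-O-benzyl-(−)-epicatechin 3-O-gallate, i.e. (2R,3R)-5,7-bis(benzyloxy)-2-[3,4-bis(benzyloxy)phenyl]chroman-3-yl 3,4,5-tris(benzyloxy)benzoate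
Conditions: 3 (1.5 equiv), DCC (1.6 equiv), DMAP (0.3 equiv), CH2Cl2, 0 °C → rt
Reagents that add atoms: none
Why: Steglich esterification should acylate the axial 3-OH through the N-acylpyridinium of the benzylated gallic acid, with retention at C3 because the C–O bond of the alcohol is not broken.

Step 3
Reactants: 4 hepta-O-benzyl-(−)-epicatechin 3-O-gallate
Product: 5 (2R,3R,4S)-5,7-bis(benzyloxy)-2-[3,4-bis(benzyloxy)phenyl]-4-(2-ethoxyethoxy)chroman-3-yl 3,4,5-tris(benzyloxy)benzoate (4β-ether)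
Conditions: DDQ (2 equiv), 2-ethoxyethanol (5 equiv), CH2Cl2, rt
Reagents that add atoms: 2-ethoxyethanol, CCOCCO
Why: DDQ benzylic oxidation abstracts hydride from C4 (cation stabilised by the dialkoxy ring A), and the alcohol should add anti to the 3-acyloxy group to give the 4β (4S) ether, although either C4 epimer would serve because C4 is ionised again in step 4.

Step 4
Reactants: 5 the 4β-(2-ethoxyethoxy) electrophile; 4 hepta-O-benzyl-(−)-epicatechin 3-O-gallate (4 equiv, excess recovered)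
Product: 6 hepta-O-benzyl-epicatechin 3-O-gallate-(4β→8)-hepta-O-benzyl-epicatechin 3-O-gallate (protected middle–bottom dimer)
Conditions: TMSOTf (0.1 equiv), CH2Cl2, −78 °C; Et3N quench
Reagents that add atoms: none
Why: Lewis-acid ionisation of the C4 ether and Friedel–Crafts attack by C8 of excess 4 should set the 4β→8 (3,4-trans) interflavan bond, the nucleophile entering anti to the 3-O-galloyl group, whose anchimeric assistance shields the α face.

Step 5
Reactants: 7 3,4-bis(benzyloxy)benzaldehyde; 8 ethyl 2-(diphenoxyphosphoryl)acetate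
Product: 9 ethyl (Z)-3-[3,4-bis(benzyloxy)phenyl]prop-2-enoate
Conditions: NaH, THF, −78 °C → 0 °C
Reagents that add atoms: none
Why: The Z-selective Horner–Wadsworth–Emmons olefination with a diaryl phosphonoacetate should give the cis-cinnamate, because the electron-poor aryloxy groups speed elimination from the kinetically formed syn adduct.

Step 6
Reactants: 9 ethyl (Z)-3-[3,4-bis(benzyloxy)phenyl]prop-2-enoate
Product: 10 ethyl (2S,3S)-3-[3,4-bis(benzyloxy)phenyl]oxirane-2-carboxylate (cis-glycidate)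
Conditions: (S,S)-N,N'-bis(3,5-di-tert-butylsalicylidene)-1,2-cyclohexanediaminomanganese chloride (6 mol%), 4-phenylpyridine N-oxide (0.25 equiv), aq. NaOCl (pH 11.3), CH2Cl2, 4 °C
Reagents that add atoms: sodium hypochlorite, [Na+].[O-]Cl
Why: Jacobsen epoxidation of a cis-cinnamate ester should give the cis-epoxide, the (S,S)-catalyst setting both new stereocentres as 2S,3S by face-selective oxygen transfer.

Step 7
Reactants: 10 ethyl (2S,3S)-3-[3,4-bis(benzyloxy)phenyl]oxirane-2-carboxylate
Product: 11 (2S,3S)-3-[3,4-bis(benzyloxy)phenyl]oxirane-2-carbaldehyde (cis-epoxy aldehyde, used crude)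
Conditions: iBu2AlH (1.1 equiv), CH2Cl2, −78 °C; aq. KNaC4H4O6 (potassium sodium tartrate)
Reagents that add atoms: none
Why: Partial reduction of an alpha-oxygenated ester should stop at the aldehyde because the chelated tetrahedral aluminium intermediate holds until work-up, and the epoxide stereocentres are not touched.

Step 8
Reactants: 11 (2S,3S)-3-[3,4-bis(benzyloxy)phenyl]oxirane-2-carbaldehyde; 12 3,5-bis(benzyloxy)phenol (1.2 equiv)
Product: 15 (2R,3R,4R)-5,7-bis(benzyloxy)-2-[3,4-bis(benzyloxy)phenyl]chromane-3,4-diol, via titanium phenoxide 13 (not isolated), via epoxy carbinol 14 (not isolated)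
Conditions: 12, Ti(OiPr)4 (1.05 equiv), PhMe, rt, then removal of iPrOH; 11, CH2Cl2, −20 °C → 40 °C; aq. tartaric acid work-up
Reagents that add atoms: none
Why: Proposed new method: the aryloxytitanium triisopropoxide 13 binds the aldehyde of 11 and delivers its ortho carbon to the carbonyl carbon through a six-membered chelated transition state (C4a–C4), after which the titanium-bound 2,3-epoxy alcohol 14 is opened at its benzylic epoxide carbon by the neighbouring phenol oxygen (O1–C2). The closest known reaction types are the ortho-specific hydroxyalkylation of titanium phenoxides with alpha-oxygenated aldehydes and the Ti(OiPr)4-assisted C3-selective opening of 2,3-epoxy alcohols, here by a tethered phenol as in epoxide-based flavan-3-ol syntheses; their union in one flask on an epoxy aldehyde is the untested part. The pyran ring (ring C of the upper unit) closes in the 6-endo-tet mode at the epoxide. C3 keeps the configuration set in step 6, C2 is formed by SN2 inversion so that the cis-epoxide gives the 2,3-cis (2R,3R) arrangement, and C4 should arise 4R by Felkin-type addition anti to the epoxide C–O bond, although either C4 epimer serves because C4 is ionised in step 9. The step needs ortho-C attack over para-C and O attack, which the titanium template secures while the equivalence of the two ortho carbons of 12 removes any further regiochemical question, and it needs 6-endo over 5-exo opening with inversion, which the electron-rich 3,4-bis(benzyloxy)phenyl group and the non-protic conditions favour.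

Step 9
Reactants: 15 (2R,3R,4R)-5,7-bis(benzyloxy)-2-[3,4-bis(benzyloxy)phenyl]chromane-3,4-diol; 6 protected middle–bottom dimer (2.5 equiv, excess recovered)
Product: 16 octadeca-O-benzyl epicatechin-(4β→8)-epicatechin 3-O-gallate-(4β→8)-epicatechin 3-O-gallate (upper 3-OH free)
Conditions: TiCl4 (2 equiv), CH2Cl2/THF 9:1, 0 °C → rt, slow addition of 15
Reagents that add atoms: none
Why: TiCl4 ionises the C4 hydroxyl of the flavan-3,4-diol and the cation is captured in a Friedel–Crafts reaction by C8 of the upper unit of 6, its most nucleophilic site, anti to the axial 3-OH, which should set the 4β (3,4-trans) centre of the upper unit.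

Step 10
Reactants: 16 octadeca-O-benzyl trimer
Product: 17 epicatechin-(4β→8)-epicatechin 3-O-gallate-(4β→8)-epicatechin 3-O-gallate (target)
Conditions: H2 (1 atm), Pd(OH)2/C, THF/MeOH/H2O, rt
Reagents that add atoms: none
Why: Hydrogenolysis should remove all eighteen benzyl ethers without touching the gallate esters, the interflavan bonds or any stereocentre.

**Compound list**

1 | (−)-epicatechin, (2R,3R) | O[C@@H]1Cc2c(O)cc(O)cc2O[C@@H]1c1ccc(O)c(O)c1 | starting material
2 | 5,7,3',4'-tetra-O-benzyl-(−)-epicatechin, (2R,3R)-5,7-bis(benzyloxy)-2-[3,4-bis(benzyloxy)phenyl]chroman-3-ol | O[C@@H]1Cc2c(OCc3ccccc3)cc(OCc3ccccc3)cc2O[C@@H]1c1ccc(OCc2ccccc2)c(OCc2ccccc2)c1 | intermediate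
3 | 3,4,5-tris(benzyloxy)benzoic acid | OC(=O)c1cc(OCc2ccccc2)c(OCc2ccccc2)c(OCc2ccccc2)c1 | starting material
4 | hepta-O-benzyl-(−)-epicatechin 3-O-gallate, (2R,3R) | O=C(O[C@@H]1Cc2c(OCc3ccccc3)cc(OCc3ccccc3)cc2O[C@@H]1c1ccc(OCc2ccccc2)c(OCc2ccccc2)c1)c1cc(OCc2ccccc2)c(OCc2ccccc2)c(OCc2ccccc2)c1 | intermediate
5 | (2R,3R,4S)-4-(2-ethoxyethoxy) derivative of 4 (4β-ether) | O=C(O[C@@H]1[C@@H](OCCOCC)c2c(OCc3ccccc3)cc(OCc3ccccc3)cc2O[C@@H]1c1ccc(OCc2ccccc2)c(OCc2ccccc2)c1)c1cc(OCc2ccccc2)c(OCc2ccccc2)c(OCc2ccccc2)c1 | intermediate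
6 | hepta-O-benzyl-epicatechin 3-O-gallate-(4β→8)-hepta-O-benzyl-epicatechin 3-O-gallate | O=C(O[C@@H]1[C@@H](c2c(OCc3ccccc3)cc(OCc3ccccc3)c3c2O[C@H](c2ccc(OCc4ccccc4)c(OCc4ccccc4)c2)[C@H](OC(=O)c2cc(OCc4ccccc4)c(OCc4ccccc4)c(OCc4ccccc4)c2)C3)c2c(OCc3ccccc3)cc(OCc3ccccc3)cc2O[C@@H]1c1ccc(OCc2ccccc2)c(OCc2ccccc2)c1)c1cc(OCc2ccccc2)c(OCc2ccccc2)c(OCc2ccccc2)c1 | intermediate
7 | 3,4-bis(benzyloxy)benzaldehyde | O=Cc1ccc(OCc2ccccc2)c(OCc2ccccc2)c1 | starting material
8 | ethyl 2-(diphenoxyphosphoryl)acetate | CCOC(=O)CP(=O)(Oc1ccccc1)Oc1ccccc1 | starting material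
9 | ethyl (Z)-3-[3,4-bis(benzyloxy)phenyl]prop-2-enoate | CCOC(=O)/C=C\c1ccc(OCc2ccccc2)c(OCc2ccccc2)c1 | intermediate
10 | ethyl (2S,3S)-3-[3,4-bis(benzyloxy)phenyl]oxirane-2-carboxylate (cis) | CCOC(=O)[C@H]1O[C@H]1c1ccc(OCc2ccccc2)c(OCc2ccccc2)c1 | intermediate
11 | (2S,3S)-3-[3,4-bis(benzyloxy)phenyl]oxirane-2-carbaldehyde (cis) | O=C[C@H]1O[C@H]1c1ccc(OCc2ccccc2)c(OCc2ccccc2)c1 | intermediate
12 | 3,5-bis(benzyloxy)phenol | Oc1cc(OCc2ccccc2)cc(OCc2ccccc2)c1 | starting material
13 | triisopropoxytitanium 3,5-bis(benzyloxy)phenoxide | CC(C)O[Ti](OC(C)C)(OC(C)C)Oc1cc(OCc2ccccc2)cc(OCc2ccccc2)c1 | intermediate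
14 | 3,5-bis(benzyloxy)-2-{(R)-[(2R,3S)-3-(3,4-bis(benzyloxy)phenyl)oxiran-2-yl](hydroxy)methyl}phenol | O[C@H](c1c(O)cc(OCc2ccccc2)cc1OCc1ccccc1)[C@H]1O[C@H]1c1ccc(OCc2ccccc2)c(OCc2ccccc2)c1 | intermediate
15 | (2R,3R,4R)-5,7-bis(benzyloxy)-2-[3,4-bis(benzyloxy)phenyl]chromane-3,4-diol (2,3-cis-3,4-cis) | O[C@@H]1[C@H](O)c2c(OCc3ccccc3)cc(OCc3ccccc3)cc2O[C@@H]1c1ccc(OCc2ccccc2)c(OCc2ccccc2)c1 | intermediate
16 | octadeca-O-benzyl epicatechin-(4β→8)-epicatechin 3-O-gallate-(4β→8)-epicatechin 3-O-gallate | O=C(O[C@@H]1[C@@H](c2c(OCc3ccccc3)cc(OCc3ccccc3)c3c2O[C@H](c2ccc(OCc4ccccc4)c(OCc4ccccc4)c2)[C@H](OC(=O)c2cc(OCc4ccccc4)c(OCc4ccccc4)c(OCc4ccccc4)c2)C3)c2c(OCc3ccccc3)cc(OCc3ccccc3)c([C@H]3c4c(OCc5ccccc5)cc(OCc5ccccc5)cc4O[C@H](c4ccc(OCc5ccccc5)c(OCc5ccccc5)c4)[C@@H]3O)c2O[C@@H]1c1ccc(OCc2ccccc2)c(OCc2ccccc2)c1)c1cc(OCc2ccccc2)c(OCc2ccccc2)c(OCc2ccccc2)c1 | intermediate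
17 | epicatechin-(4β→8)-epicatechin 3-O-gallate-(4β→8)-epicatechin 3-O-gallate | O=C(O[C@@H]1[C@@H](c2c(O)cc(O)c3c2O[C@H](c2ccc(O)c(O)c2)[C@H](OC(=O)c2cc(O)c(O)c(O)c2)C3)c2c(O)cc(O)c([C@H]3c4c(O)cc(O)cc4O[C@H](c4ccc(O)c(O)c4)[C@@H]3O)c2O[C@@H]1c1ccc(O)c(O)c1)c1cc(O)c(O)c(O)c1 | target

**Step count and risks**

Total steps: 10. Longest linear sequence: 6 steps (steps 1, 2, 3, 4, 9, 10; the branch through steps 5, 6, 7, 8, 9, 10 is equally long).

Steps most likely to fail:

Step 8. The phenoxide may attack through its para carbon or its oxygen, the first-formed benzylic carbinol may condense with a second phenol, and the epoxide may ionise at its benzylic carbon or open in the 5-exo mode, which would erode the 2,3-cis relationship. The fallback makes the same two bonds in the reverse order by known reactions and under conditions that exclude a benzylic cation. It sets out from glycidate 10 and phenol 12. With Cs2CO3 in DMF the phenoxide should open the glycidic ester at its benzylic carbon by SN2 inversion (the known regiochemistry of 3-aryl glycidates with phenoxide and thiolate nucleophiles) to give ethyl (2S,3R)-3-[3,5-bis(benzyloxy)phenoxy]-3-[3,4-bis(benzyloxy)phenyl]-2-hydroxypropanoate F1. Reduction with iBu2AlH at −78 °C should give (2S,3R)-3-[3,5-bis(benzyloxy)phenoxy]-3-[3,4-bis(benzyloxy)phenyl]-2-hydroxypropanal F2, which on treatment with MgBr2·OEt2 in CH2Cl2 should close by intramolecular Friedel–Crafts hydroxyalkylation at the ortho carbon of the aryl ether. The fallback comes back to the route at 15 (either C4 epimer is usable).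

Step 9. Attack may spread over C6 and C8 of the dimer, 15 may condense with itself through its own ring A, and the product may be extended further. The fallback assembles the chain from the top, so that each union uses a monomeric nucleophile in large excess. It sets out from 15 and 4. TiCl4-mediated coupling of 15 with 4 (4 equiv) should give tetra-O-benzyl-epicatechin-(4β→8)-hepta-O-benzyl-epicatechin 3-O-gallate F3. DDQ with 2-ethoxyethanol should oxidise the unsubstituted C4 of its lower unit, the hindered C4–H of the upper unit being shielded by the interflavan bond, to the 4β-(2-ethoxyethoxy) ether F4, and TMSOTf-mediated coupling of F4 with excess 4 comes back to the route at 16.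

Step 6. With the electron-rich cinnamate the stepwise oxygen transfer may allow bond rotation and leak to the trans-epoxide, enantioselectivity may be lower than for the parent ester, and the ring may be chlorinated. The fallback uses a concerted, alcohol-directed epoxidation. It sets out from 9. Reduction with iBu2AlH (2.2 equiv) should give (Z)-3-[3,4-bis(benzyloxy)phenyl]prop-2-en-1-ol F5. Sharpless asymmetric epoxidation (Ti(OiPr)4, D-(−)-diethyl tartrate, tBuOOH, molecular sieves, CH2Cl2, −20 °C) should give [(2R,3S)-3-[3,4-bis(benzyloxy)phenyl]oxiran-2-yl]methanol F6 with retention of the cis geometry. Parikh–Doering oxidation (SO3·pyridine, DMSO, iPr2NEt) comes back to the route at 11.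

**Further compounds**

F1 | step 8 | ethyl (2S,3R)-3-[3,5-bis(benzyloxy)phenoxy]-3-[3,4-bis(benzyloxy)phenyl]-2-hydroxypropanoate | CCOC(=O)[C@@H](O)[C@H](Oc1cc(OCc2ccccc2)cc(OCc2ccccc2)c1)c1ccc(OCc2ccccc2)c(OCc2ccccc2)c1
F2 | step 8 | (2S,3R)-3-[3,5-bis(benzyloxy)phenoxy]-3-[3,4-bis(benzyloxy)phenyl]-2-hydroxypropanal | O=C[C@@H](O)[C@H](Oc1cc(OCc2ccccc2)cc(OCc2ccccc2)c1)c1ccc(OCc2ccccc2)c(OCc2ccccc2)c1
F3 | step 9 | tetra-O-benzyl-epicatechin-(4β→8)-hepta-O-benzyl-epicatechin 3-O-gallate | O=C(O[C@@H]1Cc2c(OCc3ccccc3)cc(OCc3ccccc3)c([C@H]3c4c(OCc5ccccc5)cc(OCc5ccccc5)cc4O[C@H](c4ccc(OCc5ccccc5)c(OCc5ccccc5)c4)[C@@H]3O)c2O[C@@H]1c1ccc(OCc2ccccc2)c(OCc2ccccc2)c1)c1cc(OCc2ccccc2)c(OCc2ccccc2)c(OCc2ccccc2)c1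
F4 | step 9 | 4β-(2-ethoxyethoxy) derivative of F3 at C4 of the gallate-bearing unit | O=C(O[C@@H]1[C@@H](OCCOCC)c2c(OCc3ccccc3)cc(OCc3ccccc3)c([C@H]3c4c(OCc5ccccc5)cc(OCc5ccccc5)cc4O[C@H](c4ccc(OCc5ccccc5)c(OCc5ccccc5)c4)[C@@H]3O)c2O[C@@H]1c1ccc(OCc2ccccc2)c(OCc2ccccc2)c1)c1cc(OCc2ccccc2)c(OCc2ccccc2)c(OCc2ccccc2)c1
F5 | step 6 | (Z)-3-[3,4-bis(benzyloxy)phenyl]prop-2-en-1-ol | OC/C=C\c1ccc(OCc2ccccc2)c(OCc2ccccc2)c1
F6 | step 6 | [(2R,3S)-3-[3,4-bis(benzyloxy)phenyl]oxiran-2-yl]methanol | OC[C@H]1O[C@H]1c1ccc(OCc2ccccc2)c(OCc2ccccc2)c1
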